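**Strategy.** The bicycle is disconnected at the C1=C10 double bond of ring A. Ring B (C5–C10) is the ring of (R)-pulegone: its methyl-bearing carbon becomes C8, its carbonyl carbon C10 and its isopropylidene carbon the gem-dimethyl C4. Two α′-alkylations (chiral-pool side chain, then methyl) set the quaternary C9, and an organocopper addition at C4 brings C3–C1. The key step, an intramolecular McMurry coupling of the C10 ketone with a C1 aldehyde, closes ring A and fixes the trisubstituted alkene at C1=C10 next to quaternary C9, where any elimination would favour the C5=C10 isomer. The precursor is a monocyclic keto aldehyde. The acetylglycerol ester is added last by opening (R)-glycidyl acetate with the acid.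

Key step: step 9

Remark on the chemistry: halimane numbering is used (ring A = C1–C5 and C10; ring B = C5–C10; side chain C11–C16; C17 on C8; C18 and C19 on C4; C20 on C9). Monoester 1, (R)-pulegone and (S)-glycidol are taken as purchased single enantiomers; (R)-glycidyl acetate is made from (S)-glycidol in step 12.

**Step 1**
Reactants: 1 methyl hydrogen (R)-3-methylglutarate
Product: 2 methyl (3R)-5-hydroxy-3-methylpentanoate
Conditions: BH3·SMe2, THF, 0 °C to rt; MeOH quench
Reagents that add atoms: none
Why: Borane reduces the free carboxylic acid much faster than the methyl ester (chemoselective borane reduction through an acyloxyborane), and the C13 stereocentre is not touched.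

**Step 2**
Reactants: 2 methyl (3R)-5-hydroxy-3-methylpentanoate
Product: 3 methyl (3S)-5-iodo-3-methylpentanoate
Conditions: I2, PPh3, imidazole, CH2Cl2, 0 °C
Reagents that add atoms: iodine, II
Why: Appel-type iodination displaces the alkoxyphosphonium ion of the primary alcohol by SN2 before the hydroxy ester can lactonise (the descriptor changes only because iodine raises the CIP priority of that arm).

**Step 3**
Reactants: 3 methyl (3S)-5-iodo-3-methylpentanoate
Product: 4 (3S)-5-iodo-3-methylpentan-1-ol
Conditions: i-Bu2AlH (2.2 equiv), CH2Cl2, −78 to −20 °C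
Reagents that add atoms: none
Why: Hydride reduction of the ester to the primary alcohol is fast at low temperature, where a primary alkyl iodide is inert to i-Bu2AlH.

**Step 4**
Reactants: 4 (3S)-5-iodo-3-methylpentan-1-ol
Product: 5 tert-butyl{[(3S)-5-iodo-3-methylpentyl]oxy}diphenylsilane
Conditions: TBDPSCl, imidazole, CH2Cl2, 0 °C to rt
Reagents that add atoms: tert-butyl(chloro)diphenylsilane, CC(C)(C)[Si](Cl)(c1ccccc1)c1ccccc1
Why: Silylation of the primary alcohol gives an ether that has no acidic C–H and should tolerate the enolate, organocopper, ozone and low-valent titanium steps, and it intercepts the iodo alcohol before it can close to a tetrahydropyran.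

**Step 5**
Reactants: 6 (R)-(+)-pulegone; 5 tert-butyl{[(3S)-5-iodo-3-methylpentyl]oxy}diphenylsilane
Product: 7 (3R)-2-[(3R)-5-{[tert-butyl(diphenyl)silyl]oxy}-3-methylpentyl]-3-methyl-6-(propan-2-ylidene)cyclohexan-1-one (both C2 epimers)
Conditions: 6, LiN(i-Pr)2, THF, −78 °C; then 5, DMPU, −78 to 0 °C
Reagents that add atoms: none
Why: Kinetic deprotonation of the enone takes the α′-CH2 (C9) and gives the cross-conjugated enolate, which is C-alkylated by the primary iodide (enolate SN2 alkylation); the C9 configuration formed here is erased in step 6.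

**Step 6**
Reactants: 7 (3R)-2-[(3R)-5-{[tert-butyl(diphenyl)silyl]oxy}-3-methylpentyl]-3-methyl-6-(propan-2-ylidene)cyclohexan-1-one
Product: 8 (2R,3R)-2-[(3R)-5-{[tert-butyl(diphenyl)silyl]oxy}-3-methylpentyl]-2,3-dimethyl-6-(propan-2-ylidene)cyclohexan-1-one
Conditions: LiN(i-Pr)2, THF, −78 to −30 °C; then MeI, DMPU, −78 to 0 °C
Reagents that add atoms: iodomethane, CI
Why: In the tetrasubstituted C9 enolate, A(1,2) strain with the C9 chain holds the C8 methyl pseudoaxial, so iodomethane should enter axially on the opposite face (enolate alkylation anti to the β-substituent); this sets quaternary C9 with C20 trans and the chain cis to C17.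

**Step 7**
Reactants: 8 (2R,3R)-2-[(3R)-5-{[tert-butyl(diphenyl)silyl]oxy}-3-methylpentyl]-2,3-dimethyl-6-(propan-2-ylidene)cyclohexan-1-one
Product: 10 (2R,3R,6S)-2-[(3R)-5-{[tert-butyl(diphenyl)silyl]oxy}-3-methylpentyl]-2,3-dimethyl-6-(2-methylhex-5-en-2-yl)cyclohexan-1-one, via trimethylsilyl enol ether 9 (not isolated)
Conditions: CH2=CHCH2CH2MgBr, CuBr·SMe2 (10 mol%), Me3SiCl, THF, −78 to −30 °C; then NaOMe (cat.), MeOH, rt to 40 °C; chromatography
Reagents that add atoms: but-3-enylmagnesium bromide, C=CCC[Mg]Br; chlorotrimethylsilane, C[Si](C)(C)Cl (its silyl group is present in 9 only)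
Why: Copper-catalysed, silyl chloride-accelerated conjugate addition to the β,β-disubstituted enone creates quaternary C4 as it does with pulegone itself, and methoxide then cleaves the silyl enol ether and equilibrates C5 towards the epimer with the tert-alkyl group and C17 both equatorial and the C9 chain axial (thermodynamic control; the minor C5 epimer is separated and re-equilibrated).

**Step 8**
Reactants: 10 (2R,3R,6S)-2-[(3R)-5-{[tert-butyl(diphenyl)silyl]oxy}-3-methylpentyl]-2,3-dimethyl-6-(2-methylhex-5-en-2-yl)cyclohexan-1-one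
Product: 11 4-[(1S,3R,4R)-3-[(3R)-5-{[tert-butyl(diphenyl)silyl]oxy}-3-methylpentyl]-3,4-dimethyl-2-oxocyclohexyl]-4-methylpentanal
Conditions: O3, CH2Cl2, −78 °C; then Me2S, −78 °C to rt; used crude
Reagents that add atoms: ozone, [O-][O+]=O
Why: Ozonolysis with reductive work-up cleaves the only C=C bond, the terminal alkene, to the C1 aldehyde without touching the hindered ketone or the silyl ether.

**Step 9**
Reactants: 11 4-[(1S,3R,4R)-3-[(3R)-5-{[tert-butyl(diphenyl)silyl]oxy}-3-methylpentyl]-3,4-dimethyl-2-oxocyclohexyl]-4-methylpentanal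
Product: 12 tert-butyl{[(3R)-3-methyl-5-[(1R,2R,4aS)-1,2,5,5-tetramethyl-1,2,3,4,4a,5,6,7-octahydronaphthalen-1-yl]pentyl]oxy}diphenylsilane
Conditions: TiCl3(DME)1.5, Zn–Cu couple, DME, reflux; 11 added by syringe pump at high dilution, then reflux
Reagents that add atoms: none
Why: Low-valent titanium made from TiCl3(DME)1.5 and Zn–Cu transfers an electron to the unhindered C1 aldehyde, the ketyl adds across to the C10 ketone to give a titanium-bound C1–C10 pinacolate, and this is deoxygenated on the titanium surface at reflux to the C1=C10 alkene. The closest known reaction type is the intramolecular McMurry coupling of keto aldehydes to cycloalkenes, which is established for six-membered rings and for hindered ketones. Ring A is closed by a six-membered reductive carbonyl–carbonyl coupling (C1–C10 bond formation, formally a 6-exo ketyl addition) followed by loss of both oxygens. No stereocentre is created; C5, C8, C9 and C13 are carried through, and C5 should not epimerise because the aldehyde is consumed quickly and the C5–H is shielded by quaternary C4. The step needs positional selectivity of the alkene and intramolecular over intermolecular coupling: the first is fixed by the positions of the two carbonyl groups, which excludes the tetrasubstituted C5=C10 isomer that a dehydration would favour, and the second is secured by slow addition at high dilution.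

**Step 10**
Reactants: 12 tert-butyl{[(3R)-3-methyl-5-[(1R,2R,4aS)-1,2,5,5-tetramethyl-1,2,3,4,4a,5,6,7-octahydronaphthalen-1-yl]pentyl]oxy}diphenylsilane
Product: 13 (3R)-3-methyl-5-[(1R,2R,4aS)-1,2,5,5-tetramethyl-1,2,3,4,4a,5,6,7-octahydronaphthalen-1-yl]pentan-1-ol
Conditions: Bu4NF, THF, rt
Reagents that add atoms: none
Why: Fluoride cleaves the Si–O bond (desilylation) under conditions that leave the hindered trisubstituted alkene untouched.

**Step 11**
Reactants: 13 (3R)-3-methyl-5-[(1R,2R,4aS)-1,2,5,5-tetramethyl-1,2,3,4,4a,5,6,7-octahydronaphthalen-1-yl]pentan-1-ol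
Product: 14 (3R)-3-methyl-5-[(1R,2R,4aS)-1,2,5,5-tetramethyl-1,2,3,4,4a,5,6,7-octahydronaphthalen-1-yl]pentanoic acid
Conditions: TEMPO (cat.), PhI(OAc)2 (2.2 equiv), MeCN/H2O, rt
Reagents that add atoms: water, O
Why: The oxoammonium ion from TEMPO oxidises the primary alcohol to the aldehyde and, through its hydrate, to the acid under near-neutral conditions that should not isomerise the C1=C10 alkene (TEMPO/hypervalent iodine oxidation).

**Step 12**
Reactants: 15 (S)-glycidol
Product: 16 (R)-glycidyl acetate, [(2R)-oxiran-2-yl]methyl acetate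
Conditions: Ac2O, Et3N, DMAP (cat.), CH2Cl2, 0 °C
Reagents that add atoms: acetic anhydride, CC(=O)OC(C)=O
Why: DMAP-catalysed acetylation of the primary alcohol leaves the epoxide and its stereocentre intact (the descriptor changes from S to R only through CIP priorities).

**Step 13**
Reactants: 14 (3R)-3-methyl-5-[(1R,2R,4aS)-1,2,5,5-tetramethyl-1,2,3,4,4a,5,6,7-octahydronaphthalen-1-yl]pentanoic acid; 16 (R)-glycidyl acetate
Product: 17 (2S)-3-(acetyloxy)-2-hydroxypropyl (3R)-3-methyl-5-[(1R,2R,4aS)-1,2,5,5-tetramethyl-1,2,3,4,4a,5,6,7-octahydronaphthalen-1-yl]pentanoate (target)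
Conditions: 16 (2 equiv), Bu4NBr (10 mol%), toluene, 80 °C
Reagents that add atoms: none
Why: Halide-catalysed opening of the terminal epoxide by the carboxylic acid occurs at the unsubstituted CH2, so the C–O bond at the glycerol stereocentre is never broken and the secondary hydroxyl is released between the two primary esters (regioselective epoxide opening by a carboxylic acid).

**Compound list**

1 | methyl hydrogen (R)-3-methylglutarate | COC(=O)C[C@H](C)CC(=O)O | starting material
2 | methyl (3R)-5-hydroxy-3-methylpentanoate | COC(=O)C[C@H](C)CCO | intermediate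
3 | methyl (3S)-5-iodo-3-methylpentanoate | COC(=O)C[C@H](C)CCI | intermediate
4 | (3S)-5-iodo-3-methylpentan-1-ol | OCC[C@H](C)CCI | intermediate
5 | tert-butyl{[(3S)-5-iodo-3-methylpentyl]oxy}diphenylsilane | CC(C)(C)[Si](c1ccccc1)(c1ccccc1)OCC[C@H](C)CCI | intermediate
6 | (R)-(+)-pulegone | C[C@@H]1CCC(=C(C)C)C(=O)C1 | starting material
7 | (3R)-2-[(3R)-5-{[tert-butyl(diphenyl)silyl]oxy}-3-methylpentyl]-3-methyl-6-(propan-2-ylidene)cyclohexan-1-one, C2 epimers | CC(C)(C)[Si](c1ccccc1)(c1ccccc1)OCC[C@H](C)CCC1C(=O)C(=C(C)C)CC[C@H]1C | intermediate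
8 | (2R,3R)-2-[(3R)-5-{[tert-butyl(diphenyl)silyl]oxy}-3-methylpentyl]-2,3-dimethyl-6-(propan-2-ylidene)cyclohexan-1-one | CC(C)(C)[Si](c1ccccc1)(c1ccccc1)OCC[C@H](C)CC[C@@]1(C)C(=O)C(=C(C)C)CC[C@H]1C | intermediate
9 | {[(5R,6R)-6-[(3R)-5-{[tert-butyl(diphenyl)silyl]oxy}-3-methylpentyl]-5,6-dimethyl-2-(2-methylhex-5-en-2-yl)cyclohex-1-en-1-yl]oxy}trimethylsilane | CC(C)(C)[Si](c1ccccc1)(c1ccccc1)OCC[C@H](C)CC[C@@]1(C)C(O[Si](C)(C)C)=C(C(C)(C)CCC=C)CC[C@H]1C | intermediate (not isolated)
10 | (2R,3R,6S)-2-[(3R)-5-{[tert-butyl(diphenyl)silyl]oxy}-3-methylpentyl]-2,3-dimethyl-6-(2-methylhex-5-en-2-yl)cyclohexan-1-one | CC(C)(C)[Si](c1ccccc1)(c1ccccc1)OCC[C@H](C)CC[C@@]1(C)C(=O)[C@H](C(C)(C)CCC=C)CC[C@H]1C | intermediate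
11 | 4-[(1S,3R,4R)-3-[(3R)-5-{[tert-butyl(diphenyl)silyl]oxy}-3-methylpentyl]-3,4-dimethyl-2-oxocyclohexyl]-4-methylpentanal | CC(C)(C)[Si](c1ccccc1)(c1ccccc1)OCC[C@H](C)CC[C@@]1(C)C(=O)[C@H](C(C)(C)CCC=O)CC[C@H]1C | intermediate
12 | tert-butyl{[(3R)-3-methyl-5-[(1R,2R,4aS)-1,2,5,5-tetramethyl-1,2,3,4,4a,5,6,7-octahydronaphthalen-1-yl]pentyl]oxy}diphenylsilane | CC(C)(C)[Si](c1ccccc1)(c1ccccc1)OCC[C@H](C)CC[C@@]1(C)C2=CCCC(C)(C)[C@@H]2CC[C@H]1C | intermediate
13 | (3R)-3-methyl-5-[(1R,2R,4aS)-1,2,5,5-tetramethyl-1,2,3,4,4a,5,6,7-octahydronaphthalen-1-yl]pentan-1-ol | OCC[C@H](C)CC[C@@]1(C)C2=CCCC(C)(C)[C@@H]2CC[C@H]1C | intermediate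
14 | (3R)-3-methyl-5-[(1R,2R,4aS)-1,2,5,5-tetramethyl-1,2,3,4,4a,5,6,7-octahydronaphthalen-1-yl]pentanoic acid | OC(=O)C[C@H](C)CC[C@@]1(C)C2=CCCC(C)(C)[C@@H]2CC[C@H]1C | intermediate
15 | (S)-glycidol | OC[C@H]1CO1 | starting material
16 | (R)-glycidyl acetate | CC(=O)OC[C@H]1CO1 | intermediate
17 | (2S)-3-(acetyloxy)-2-hydroxypropyl (3R)-3-methyl-5-[(1R,2R,4aS)-1,2,5,5-tetramethyl-1,2,3,4,4a,5,6,7-octahydronaphthalen-1-yl]pentanoate | CC(=O)OC[C@H](O)COC(=O)C[C@H](C)CC[C@@]1(C)C2=CCCC(C)(C)[C@@H]2CC[C@H]1C | target

**Step count.** Total: 13 steps. Longest linear sequence: 12 steps (steps 1–11 and 13, from 1); step 12 is a one-step side branch.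

**Steps most likely to fail**

Step 9 (key step). The coupling may stop at the titanium pinacolate because deoxygenation of the hindered tertiary C10–O bond is slow, or the aldehyde may be reduced or couple intermolecularly before it reaches the hindered ketone. The fallback separates ring closure from deoxygenation and sets out from 11. SmI2 (THF, t-BuOH, −78 °C to rt, high dilution) should effect the ketyl cyclisation at low temperature and give the cis-C1,C10-diol F1. Heating with 1,1′-thiocarbonyldiimidazole in toluene should convert it into the cyclic thionocarbonate F2. Corey–Winter fragmentation with P(OMe)3 at reflux then removes both oxygens by stereospecific syn-elimination, which again can only give the C1=C10 alkene, and the route is rejoined at 12.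

Step 7. Transfer of the alkyl group from copper to the twisted, α′-quaternary, β,β-disubstituted enone may be slow, so that 1,2-addition or enolisation by the Grignard reagent competes; in addition the equilibrium at C5 may be less one-sided than expected. The fallback replaces the organometallic nucleophile by Lewis-acid activation and sets out from 8. Hosomi–Sakurai allylation (allyltrimethylsilane, TiCl4, CH2Cl2, −78 °C; then NaOMe, MeOH for the C5 equilibration) should give the allyl ketone F3, in which CH2–CH=CH2 supplies C3–C1. Anti-Markovnikov hydroboration–oxidation (9-BBN, THF; then NaBO3·4H2O) should lead to the primary alcohol F4, and Dess–Martin oxidation rejoins the route at 11. In either variant the C5 epimers are separated as ketones and the minor one is returned to the methoxide equilibration.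

Step 6. Once the α′-hydrogen is tertiary, γ-deprotonation of the isopropylidene methyl groups may compete and lead to alkylation at C5, and the unactivated iodide of step 5 may already alkylate sluggishly. The fallback generates the same C9 enolate regiospecifically by conjugate reduction instead of deprotonation; it sets out from 5 and 6. Kornblum-type oxidation of iodide 5 (Me3NO, DMSO, rt) should give the aldehyde F5. Aldol addition of the α′-lithium enolate of 6 (LiN(i-Pr)2, THF, −78 °C) should give the β-hydroxy ketone F6, and mesylation–elimination (MsCl, Et3N; then DBU) the cross-conjugated dienone F7. LiBH(s-Bu)3 (THF, −78 °C) should add hydride 1,4 to the less substituted C11=C9 enone, and trapping of the resulting C9 enolate with iodomethane, with the same facial preference as in step 6, rejoins the route at 8.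

**Further compounds**

F1 | step 9 | cis-C1,C10-diol (pinacol) of the decalin, tert-butyl{[(3R)-5-[(1R,2R,4aS)-8,8a-dihydroxy-1,2,5,5-tetramethyldecahydronaphthalen-1-yl]-3-methylpentyl]oxy}diphenylsilane, configuration at the two carbinol carbons not assigned | CC(C)(C)[Si](c1ccccc1)(c1ccccc1)OCC[C@H](C)CC[C@@]1(C)C2(O)C(O)CCC(C)(C)[C@@H]2CC[C@H]1C
F2 | step 9 | cyclic thionocarbonate of F1 | CC(C)(C)[Si](c1ccccc1)(c1ccccc1)OCC[C@H](C)CC[C@@]1(C)C23OC(=S)OC2CCC(C)(C)[C@@H]3CC[C@H]1C
F3 | step 7 | (2R,3R,6S)-2-[(3R)-5-{[tert-butyl(diphenyl)silyl]oxy}-3-methylpentyl]-2,3-dimethyl-6-(2-methylpent-4-en-2-yl)cyclohexan-1-one | CC(C)(C)[Si](c1ccccc1)(c1ccccc1)OCC[C@H](C)CC[C@@]1(C)C(=O)[C@H](C(C)(C)CC=C)CC[C@H]1C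
F4 | step 7 | (2R,3R,6S)-2-[(3R)-5-{[tert-butyl(diphenyl)silyl]oxy}-3-methylpentyl]-6-(5-hydroxy-2-methylpentan-2-yl)-2,3-dimethylcyclohexan-1-one | CC(C)(C)[Si](c1ccccc1)(c1ccccc1)OCC[C@H](C)CC[C@@]1(C)C(=O)[C@H](C(C)(C)CCCO)CC[C@H]1C
F5 | step 6 | (3S)-5-{[tert-butyl(diphenyl)silyl]oxy}-3-methylpentanal | CC(C)(C)[Si](c1ccccc1)(c1ccccc1)OCC[C@H](C)CC=O
F6 | step 6 | aldol adduct, (3R)-2-[5-{[tert-butyl(diphenyl)silyl]oxy}-1-hydroxy-3-methylpentyl]-3-methyl-6-(propan-2-ylidene)cyclohexan-1-one, carbinol and C2 epimers | CC(C)(C)[Si](c1ccccc1)(c1ccccc1)OCC[C@H](C)CC(O)C1C(=O)C(=C(C)C)CC[C@H]1C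
F7 | step 6 | cross-conjugated dienone, (3R)-2-[5-{[tert-butyl(diphenyl)silyl]oxy}-3-methylpentylidene]-3-methyl-6-(propan-2-ylidene)cyclohexan-1-one, alkene geometry not relevant | CC(C)(C)[Si](c1ccccc1)(c1ccccc1)OCC[C@H](C)CC=C1C(=O)C(=C(C)C)CC[C@H]1C
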